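**Strategy.** The aryl ketone is disconnected at the bond between the carbonyl carbon and C1 of the resorcinol ring A. Because ring A carries a hydroxyl on C2, ortho to that bond, the ketone is the photo-Fries isomer of an aryl ester. The key step irradiates the 3-hydroxyphenyl ester of the ring B propanoic acid: the acyl group moves from oxygen to carbon and the 2-hydroxyl is unveiled in one reagent-free operation. Acyl return at C4 or C6 of the resorcinol unit gives the same 2,4-dihydroxyphenyl ketone. The ester comes from a chromene aldehyde (two aryl ether rearrangements on 3,4-dihydroxybenzaldehyde) by reductive Knoevenagel alkylation of Meldrum's acid and phenolysis with resorcinol.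

Key step: step 8

Remark: ring A is the 2,4-dihydroxyphenyl ring and ring B the benzene ring of the chromene (chromene atoms O1, C2, C3, C4, C4a, C5 to C8, C8a). The target has no stereocentre, so no stereocontrol is needed; the transient sp3 centres in 10, 16 and 18 are racemic.

**Step 1**
Reactants: 1 3,4-dihydroxybenzaldehyde; 2 3-chloro-3-methylbut-1-yne
Product: 3 3-hydroxy-4-[(2-methylbut-3-yn-2-yl)oxy]benzaldehyde
Conditions: K2CO3 (1.1 equiv), KI (cat.), CuI (cat.), DMF, 25 to 50 °C
Reagents that add atoms: none
Why: The 4-hydroxyl, para to the formyl group, is the more acidic phenol, so with about one equivalent of base its phenoxide alone should be alkylated by the copper-acetylide-activated tertiary propargylic chloride (copper-catalysed propargylic etherification of the Williamson type).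

**Step 2**
Reactants: 3 3-hydroxy-4-[(2-methylbut-3-yn-2-yl)oxy]benzaldehyde
Product: 6 8-hydroxy-2,2-dimethyl-2H-chromene-6-carbaldehyde, via allenyl catechol 4 (not isolated), via ortho-quinone methide 5 (not isolated)
Conditions: PhNEt2, 190 °C
Reagents that add atoms: none
Why: Aromatic propargyl Claisen rearrangement to C5, the only free ortho position, then tautomerisation to 4, a [1,5]-hydrogen shift to 5 and oxa-6π electrocyclisation should close the 2,2-dimethylchromene ring.

**Step 3**
Reactants: 7 2-methylbut-3-en-2-ol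
Product: 8 tert-butyl 2-methylbut-3-en-2-yl carbonate
Conditions: n-BuLi, THF, 0 °C; then Boc2O, 0 to 25 °C
Reagents that add atoms: di-tert-butyl dicarbonate, CC(C)(C)OC(=O)OC(=O)OC(C)(C)C
Why: The lithium alkoxide of the tertiary allylic alcohol should be acylated cleanly by Boc2O (alkoxide O-acylation) to give the mixed carbonate.

**Step 4**
Reactants: 6 8-hydroxy-2,2-dimethyl-2H-chromene-6-carbaldehyde; 8 tert-butyl 2-methylbut-3-en-2-yl carbonate
Product: 9 2,2-dimethyl-8-[(2-methylbut-3-en-2-yl)oxy]-2H-chromene-6-carbaldehyde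
Conditions: Pd(PPh3)4 (cat.), THF, 0 °C
Reagents that add atoms: none
Why: Tsuji–Trost O-allylation: decarboxylative ionisation gives a 1,1-dimethylallyl palladium complex and tert-butoxide, which deprotonates the phenol, and under kinetic control the phenoxide should attack the more substituted allyl terminus to give the tertiary ether.

**Step 5**
Reactants: 9 2,2-dimethyl-8-[(2-methylbut-3-en-2-yl)oxy]-2H-chromene-6-carbaldehyde
Product: 11 8-hydroxy-2,2-dimethyl-7-(3-methylbut-2-en-1-yl)-2H-chromene-6-carbaldehyde, via Claisen dienone 10 (not isolated)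
Conditions: PhMe, 110 °C (sealed tube)
Reagents that add atoms: none
Why: Aromatic Claisen rearrangement ([3,3]) to C7, the only ortho position bearing hydrogen (C8a is blocked by O1), with allyl inversion turning the 1,1-dimethylallyl ether into the C-prenyl group, followed by enolisation of 10 to the phenol.

**Step 6**
Reactants: 11 8-hydroxy-2,2-dimethyl-7-(3-methylbut-2-en-1-yl)-2H-chromene-6-carbaldehyde; 12 2,2-dimethyl-1,3-dioxane-4,6-dione (Meldrum's acid)
Product: 14 5-{[8-hydroxy-2,2-dimethyl-7-(3-methylbut-2-en-1-yl)-2H-chromen-6-yl]methyl}-2,2-dimethyl-1,3-dioxane-4,6-dione, via arylidene Meldrum's acid 13 (not isolated)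
Conditions: Hantzsch ester (diethyl 2,6-dimethyl-1,4-dihydropyridine-3,5-dicarboxylate, 1.1 equiv), L-proline (cat.), EtOH, 25 °C
Reagents that add atoms: none
Why: Proline-catalysed Knoevenagel condensation gives the strongly electrophilic arylidene 13, which the Hantzsch ester should reduce at once by hydride transfer (organocatalytic reductive Knoevenagel alkylation); the prenyl and chromene alkenes are not hydride acceptors and should stay untouched.

**Step 7**
Reactants: 14 5-{[8-hydroxy-2,2-dimethyl-7-(3-methylbut-2-en-1-yl)-2H-chromen-6-yl]methyl}-2,2-dimethyl-1,3-dioxane-4,6-dione; 15 resorcinol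
Product: 17 3-hydroxyphenyl 3-[8-hydroxy-2,2-dimethyl-7-(3-methylbut-2-en-1-yl)-2H-chromen-6-yl]propanoate, via malonic half ester 16 (not isolated)
Conditions: resorcinol (5 equiv), pyridine, Cu powder (cat.), 110 °C
Reagents that add atoms: none
Why: Phenolysis of the Meldrum's acid ring releases acetone and gives the aryl hydrogen malonate 16, which should decarboxylate under the copper/pyridine conditions (alcoholysis–decarboxylation of a 5-monosubstituted Meldrum's acid); excess resorcinol favours the monoester, and the hindered C8 phenol of ring B should not compete.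

**Step 8**
Reactants: 17 3-hydroxyphenyl 3-[8-hydroxy-2,2-dimethyl-7-(3-methylbut-2-en-1-yl)-2H-chromen-6-yl]propanoate
Product: 19 1-(2,4-dihydroxyphenyl)-3-[8-hydroxy-2,2-dimethyl-7-(3-methylbut-2-en-1-yl)-2H-chromen-6-yl]propan-1-one, via acyl cyclohexadienone 18 (not isolated)
Conditions: hν (254 nm, low-pressure Hg lamp), degassed MeCN (5 mM), quartz flow reactor, 20 °C, partial conversion, 17 recycled
Reagents that add atoms: none
Why: Excitation of the aryl ester chromophore of ring A leads through its dissociative state to homolysis of the acyl–oxygen bond; the caged 3-hydroxyphenoxyl/acyl radical pair recombines at a ring carbon ortho or para to the former ester oxygen, and the cyclohexadienone 18 enolises, so the acyl carbon–aryl carbon bond forms and the C2 hydroxyl of ring A is released together (photo-Fries rearrangement; the closest precedent is the light-induced conversion of resorcinol monobenzoate into 2,4-dihydroxybenzophenone). No ring is closed and no stereocentre is created. The step needs regioselectivity on ring A and chemoselectivity against ring B: recombination at C6 (ortho) and at C4 (para) of the 3-hydroxyphenyl ester both deliver the same 2,4-dihydroxyphenyl ketone, and only the crowded C2 between the two oxygens would give the 2,6-isomer. The chromene of ring B also absorbs, but its photochemical ring opening to the ortho-quinone allide should revert thermally at 20 °C in an aprotic, non-nucleophilic solvent; MeCN as a hydrogen-bond acceptor ties up the C8 hydroxyl and so disfavours proton transfer to the prenyl alkene, and dilution with exclusion of O2 suppresses chromene dimerisation and oxidation. The product is an ortho-hydroxyaryl ketone that dissipates light by excited-state proton transfer, so it should accumulate.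

**Compound list**
1 | 3,4-dihydroxybenzaldehyde | O=Cc1ccc(O)c(O)c1 | starting material
2 | 3-chloro-3-methylbut-1-yne | C#CC(C)(C)Cl | starting material
3 | 3-hydroxy-4-[(2-methylbut-3-yn-2-yl)oxy]benzaldehyde | O=Cc1ccc(OC(C)(C)C#C)c(O)c1 | intermediate
4 | 3,4-dihydroxy-5-(3-methylbuta-1,2-dien-1-yl)benzaldehyde (allenyl catechol) | O=Cc1cc(O)c(O)c(C=C=C(C)C)c1 | intermediate (not isolated)
5 | (Z)-5-hydroxy-3-(3-methylbut-2-en-1-ylidene)-4-oxocyclohexa-1,5-diene-1-carbaldehyde (ortho-quinone methide) | O=CC1=C/C(=C/C=C(C)C)C(=O)C(O)=C1 | intermediate (not isolated)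
6 | 8-hydroxy-2,2-dimethyl-2H-chromene-6-carbaldehyde | O=Cc1cc(O)c2OC(C)(C)C=Cc2c1 | intermediate
7 | 2-methylbut-3-en-2-ol | C=CC(C)(C)O | starting material
8 | tert-butyl 2-methylbut-3-en-2-yl carbonate | C=CC(C)(C)OC(=O)OC(C)(C)C | intermediate
9 | 2,2-dimethyl-8-[(2-methylbut-3-en-2-yl)oxy]-2H-chromene-6-carbaldehyde | O=Cc1cc(OC(C)(C)C=C)c2OC(C)(C)C=Cc2c1 | intermediate
10 | 2,2-dimethyl-7-(3-methylbut-2-en-1-yl)-8-oxo-7,8-dihydro-2H-chromene-6-carbaldehyde (racemic Claisen dienone) | O=CC1=CC2=C(OC(C)(C)C=C2)C(=O)C1CC=C(C)C | intermediate (not isolated)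
11 | 8-hydroxy-2,2-dimethyl-7-(3-methylbut-2-en-1-yl)-2H-chromene-6-carbaldehyde | O=Cc1cc2C=CC(C)(C)Oc2c(O)c1CC=C(C)C | intermediate
12 | 2,2-dimethyl-1,3-dioxane-4,6-dione (Meldrum's acid) | CC1(C)OC(=O)CC(=O)O1 | starting material
13 | 5-{[8-hydroxy-2,2-dimethyl-7-(3-methylbut-2-en-1-yl)-2H-chromen-6-yl]methylidene}-2,2-dimethyl-1,3-dioxane-4,6-dione | CC(C)=CCc1c(C=C2C(=O)OC(C)(C)OC2=O)cc2C=CC(C)(C)Oc2c1O | intermediate (not isolated)
14 | 5-{[8-hydroxy-2,2-dimethyl-7-(3-methylbut-2-en-1-yl)-2H-chromen-6-yl]methyl}-2,2-dimethyl-1,3-dioxane-4,6-dione | CC(C)=CCc1c(CC2C(=O)OC(C)(C)OC2=O)cc2C=CC(C)(C)Oc2c1O | intermediate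
15 | resorcinol (benzene-1,3-diol) | Oc1cccc(O)c1 | starting material
16 | 2-{[8-hydroxy-2,2-dimethyl-7-(3-methylbut-2-en-1-yl)-2H-chromen-6-yl]methyl}-3-(3-hydroxyphenoxy)-3-oxopropanoic acid (racemic) | CC(C)=CCc1c(CC(C(=O)O)C(=O)Oc2cccc(O)c2)cc2C=CC(C)(C)Oc2c1O | intermediate (not isolated)
17 | 3-hydroxyphenyl 3-[8-hydroxy-2,2-dimethyl-7-(3-methylbut-2-en-1-yl)-2H-chromen-6-yl]propanoate | CC(C)=CCc1c(CCC(=O)Oc2cccc(O)c2)cc2C=CC(C)(C)Oc2c1O | intermediate
18 | 3-hydroxy-6-{3-[8-hydroxy-2,2-dimethyl-7-(3-methylbut-2-en-1-yl)-2H-chromen-6-yl]propanoyl}cyclohexa-2,4-dien-1-one (racemic) | CC(C)=CCc1c(CCC(=O)C2C=CC(O)=CC2=O)cc2C=CC(C)(C)Oc2c1O | intermediate (not isolated)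
19 | 1-(2,4-dihydroxyphenyl)-3-[8-hydroxy-2,2-dimethyl-7-(3-methylbut-2-en-1-yl)-2H-chromen-6-yl]propan-1-one | CC(C)=CCc1c(CCC(=O)c2ccc(O)cc2O)cc2c(c1O)OC(C)(C)C=C2 | target

**Count.** Total steps: 8. Longest linear sequence: 7 steps (steps 1, 2, 4, 5, 6, 7, 8); step 3 prepares the allylating reagent.

**Steps most likely to fail**

Step 8. Most of the light may be absorbed by the chromene of ring B rather than the ester. Material may then be lost irreversibly through hydrogen shift in the ring-opened chromene or chromene dimerisation, through light-induced cyclisation of the prenyl phenol, or through cage escape of the radical pair; product absorption may also stall conversion. The fallback sets out from 14 and returns at 19, forming the same bond by polar addition. Heating 14 with N,O-dimethylhydroxylamine hydrochloride in pyridine (100 °C) should give, by aminolysis and decarboxylation, the Weinreb amide 3-[8-hydroxy-2,2-dimethyl-7-(3-methylbut-2-en-1-yl)-2H-chromen-6-yl]-N-methoxy-N-methylpropanamide F1. Commercial 4-bromoresorcinol is protected (MOMCl, i-Pr2NEt, CH2Cl2) as 1-bromo-2,4-bis(methoxymethoxy)benzene F2. Bromine–lithium exchange of F2 (n-BuLi, THF, −78 °C) and addition of the aryllithium in excess to F1 (the first equivalent deprotonates the C8 phenol) should give the ketone 1-[2,4-bis(methoxymethoxy)phenyl]-3-[8-hydroxy-2,2-dimethyl-7-(3-methylbut-2-en-1-yl)-2H-chromen-6-yl]propan-1-one F3. Mild acid methanolysis (HCl cat., MeOH, 25 to 40 °C) then removes both acetals to give 19.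

Step 7. Decarboxylation of the half ester may be incomplete, resorcinol may be acylated twice, or the acyl group may be transferred to the C8 phenol of a second molecule. The fallback sets out from 14 and returns at 17. Hydrolysis with decarboxylation (pyridine–H2O, 100 °C) should give 3-[8-hydroxy-2,2-dimethyl-7-(3-methylbut-2-en-1-yl)-2H-chromen-6-yl]propanoic acid F4. Steglich esterification of F4 with excess resorcinol (EDC·HCl, DMAP cat., CH2Cl2–THF, 0 to 25 °C) then gives 17.

Step 4. Zerovalent palladium may re-ionise the tertiary ether, and the product may drift to the linear prenyl ether. The Claisen step would then deliver a 1,1-dimethylallyl group at C7. The fallback sets out from 6 and returns at 9. Alkylation of 6 with 2 (K2CO3, KI, CuI, acetone, 56 °C) should give 2,2-dimethyl-8-[(2-methylbut-3-yn-2-yl)oxy]-2H-chromene-6-carbaldehyde F5. Semihydrogenation of the terminal alkyne (H2 1 atm, Pd/CaCO3 poisoned with Pb(OAc)2, quinoline, EtOAc, 20 °C) then gives 9; the chromene alkene and the aldehyde should survive.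

**Further compounds**
F1 | step 8 | 3-[8-hydroxy-2,2-dimethyl-7-(3-methylbut-2-en-1-yl)-2H-chromen-6-yl]-N-methoxy-N-methylpropanamide | CC(C)=CCc1c(CCC(=O)N(C)OC)cc2C=CC(C)(C)Oc2c1O
F2 | step 8 | 1-bromo-2,4-bis(methoxymethoxy)benzene | COCOc1ccc(Br)c(OCOC)c1
F3 | step 8 | 1-[2,4-bis(methoxymethoxy)phenyl]-3-[8-hydroxy-2,2-dimethyl-7-(3-methylbut-2-en-1-yl)-2H-chromen-6-yl]propan-1-one | CC(C)=CCc1c(CCC(=O)c2ccc(OCOC)cc2OCOC)cc2C=CC(C)(C)Oc2c1O
F4 | step 7 | 3-[8-hydroxy-2,2-dimethyl-7-(3-methylbut-2-en-1-yl)-2H-chromen-6-yl]propanoic acid | CC(C)=CCc1c(CCC(=O)O)cc2C=CC(C)(C)Oc2c1O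
F5 | step 4 | 2,2-dimethyl-8-[(2-methylbut-3-yn-2-yl)oxy]-2H-chromene-6-carbaldehyde | O=Cc1cc(OC(C)(C)C#C)c2OC(C)(C)C=Cc2c1
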